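Remark on the chemistry: the target has no stereocentre and its SMILES defines no axial chirality, so intermediates 3, 4 and 10 are carried as racemic or diastereomeric mixtures. Phenyllithium, 4-bromoanisole and the other reagents are taken as commercial.

## Analysis of the target

Selaginellin A (11) has no fused ring system. Four six-membered carbocycles hang on a central benzene, ring A, and one of them, a cyclohexa-2,5-dienone, is joined to ring A through a single exocyclic sp2 carbon. Ring A is 1,2,3,4-tetrasubstituted: methyl at C1, the (4-hydroxyphenyl)ethynyl arm at C2, the quinone methide carbon (which also carries a phenyl group) at C3, the 4-hydroxyphenyl ring B at C4, and hydrogen at C5 and C6. There is no stereocentre, and the exocyclic double bond has no E/Z descriptor because the dienone ring is symmetric across it, so the problem is one of regiochemistry and of the order of bond formation. The sensitive groups are the quinone methide (a fuchsone, electrophilic at its central carbon), two free phenols, and an electron-rich diarylalkyne that lies ortho to a cation-stabilising benzylic carbon. The difficulty is the run of four different neighbours on ring A: C3 is buried between ring B and the alkyne, and its exocyclic carbon must receive two different aryl groups one after the other. The feature that the strategy uses is that C1–C2–C3 of ring A correspond to the ethyl-ketone methylene (carrying the methyl), the ketone carbon and the ester-bearing carbon of a β-keto ester, while C4–C5–C6 correspond to the β-, α- and carbonyl carbons of a 4-methoxycinnamaldehyde. Joining the two pieces at C3–C4 and C1–C6 gives ring A with an oxygen at C2 and an ester at C3, which are the two handles the alkyne and the quinone methide carbon need.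

## Retrosynthetic reasoning

**11 to 10.** No skeletal bond is cut first. The quinone methide of 11 is the dehydrated form of a triaryl carbinol that carries a para-hydroxyphenyl group. Going backwards, the exocyclic carbon on C3 becomes sp3 with an OH group, and the three phenolic oxygens are capped as methyl ethers, which gives carbinol 10. This keeps the electrophilic fuchsone and the acidic phenols out of every earlier stage. In the forward direction one Lewis-acid operation has to cleave three aryl methyl ethers, ionise the carbinol and let the cation collapse to the quinone methide.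

**10 to 9.** The bond between the carbinol carbon and its p-anisyl ring is cut, which leaves diaryl ketone 9 and a p-anisyl carbon nucleophile. The cut is placed here because 9 is non-enolisable, so a strong carbon nucleophile can only add to the carbonyl. The forward reaction must force an aryl group onto a carbonyl shielded by ring B and the alkynyl arm.

**9 to 8.** The carbonyl–phenyl bond is cut, which leads to ethyl ester 8 and a phenyl nucleophile. The ester is the oxidation level that the ring synthesis delivers at C3, so no redox adjustment is needed. The forward reaction must stop after one acyl substitution, and the crowding around C3, a nuisance elsewhere, is what should hold it at the ketone.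

**8 to 6 and 7, and 6 to 5.** The C2–C(sp) bond is cut, giving aryl triflate 6 and the commercial terminal alkyne 7. The alkyne is installed after ring A is complete, so that it never meets the oxidant of the ring synthesis, and before the organolithium steps, which a triflate would not survive. Triflate 6 comes from phenol 5, whose C2 oxygen is the ketone oxygen of the ring-forming step. The forward coupling has to work at a C–O bond flanked by methyl and ester, helped by the electron-withdrawing ester.

**5 to 4, 3, 1 and 2.** Ring A itself is opened at C3–C4 and C1–C6. Phenol 5 is the dehydrogenated tautomer of cyclohexenone 4. Ring 4 is the aldol condensation product of keto aldehyde 3, and 3 is the conjugate adduct of β-keto ester 1 to enal 2. Cutting here turns a contiguously tetrasubstituted benzene into two cheap acyclic partners, and the positions of methyl, oxygen, ester and aryl follow from the connectivity of 1 and 2 with no regiochemical choice. The forward reaction needs 1,4-addition before ring closure and one clean dehydrogenation.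

## Alternatives that were turned down

**Alternative 1:** Ring A would be bought as 4-chloro-2-iodotoluene A2, and the C3–carbonyl and C2–alkyne bonds would be made in one operation. In the key step Pd(OAc)2, a phosphine, norbornene A4 and Cs2CO3 would take the arylpalladium species derived from A2 through insertion of A4 and palladation of the C3–H. Acylation there by benzoic anhydride A3, extrusion of A4 and termination at C2 with alkyne 7 would give the ketone [6-chloro-2-[(4-methoxyphenyl)ethynyl]-3-methylphenyl](phenyl)methanone A1. A Suzuki coupling at the chloride of A1, aryl addition to its carbonyl and demethylation would finish the synthesis.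
- In its favour, it is the shortest plan, about four steps, and the benzoyl group of A1 arrives as a ketone, so the question of stopping an ester at mono-addition never arises. On both points it is stronger than the chosen route.
- Against it, the C–H of A2 to be palladated lies between the palladium-bearing C2 and the chlorine at C4, and the termination must then occur between a methyl and a benzoyl group. Three partners must react in a fixed order, while direct coupling of 7 at C2 of A2, acylation of the alkyne by A3 and insertion into the C–Cl bond are all open. The later Suzuki coupling would have to take place at the chloride of A1, which is ortho to the benzoyl group.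
- The chosen strategy is two steps longer, but it fixes the 1,2,3,4 pattern by a condensation whose regiochemistry cannot vary.

**Alternative 2:** Three bonds of ring A (C1–C6, C4–C5, C2–C3) would be cut. The ring would come from the ester-tethered diyne 1,3-bis(4-methoxyphenyl)-1-phenylprop-2-yn-1-yl but-2-ynoate A6 and acetylene A7. RhCl(PPh3)3 (monovalent rhodium) would cyclotrimerise A6 with A7 to the phthalide 3,4-bis(4-methoxyphenyl)-7-methyl-3-phenylisobenzofuran-1(3H)-one A5.
- In its favour, the carbinol carbon with its two different aryl groups is assembled before ring A from an unhindered ketone, so sequential aryl addition to a shielded carbonyl disappears, and the tether of A6 fixes the regiochemistry. On the first point it is stronger than the chosen route.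
- Against it, A6 is the ester of a tertiary, doubly benzylic propargylic alcohol, which is hard to acylate and prone to ionise (Meyer–Schuster-type pathways). The cyclotrimerisation needs gaseous A7 and an aryl-capped, crowded alkyne. Most seriously, the lactone carbonyl of A5 sits on C2 and must still be turned into the arylalkyne by reduction, one-carbon homologation of a hindered masked aldehyde and cross-coupling.
- The total would be about nine steps against six. The chosen route instead uses the C2 oxygen directly as the coupling handle.

**Alternative 3:** The bond between the two alkyne carbons would be cut, with the alkyne and the carbinol carbon masked together as an enol lactone. A lithium amide base would convert 6-(4-methoxyphenyl)-2,3-dimethylbenzoic acid A9 into its dianion, which would be acylated at the methyl group on C2 by methyl 4-methoxybenzoate A10. Acid would then close the isocoumarin 3,8-bis(4-methoxyphenyl)-5-methyl-1H-isochromen-1-one A8.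
- In its favour, the single lactone ring of A8 ties up both reactive carbons. Opening the lactone of A8 with a phenyl nucleophile gives a ketone beside an enolate, which should resist a second addition better than ester 8 does, so on this point it is at least as good.
- Against it, A9 already contains the complete tetrasubstituted ring A, so the plan defers the main problem and does not solve it. The acylation by A10 gives a ketone more acidic than A9, which consumes base and calls for an excess of it. The late conversion of the deoxybenzoin carbonyl released from A8 into an alkyne must also be done next to a tertiary carbinol, which can close back onto it to give a 1H-isochromene.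
- The chosen route builds ring A from acyclic material and introduces the alkyne by a plain cross-coupling.

Key step: step 1

## Route

Step 1
Reactants: 1 ethyl 3-oxopentanoate; 2 (E)-4-methoxycinnamaldehyde
Product: 5 ethyl 2-hydroxy-6-(4-methoxyphenyl)-3-methylbenzoate, via keto aldehyde Michael adduct 3 (not isolated), via cyclohexenone ester 4 (not isolated)
Conditions: pyrrolidine (20 mol %), PhCO2H (20 mol %), DMSO, rt to 60 °C; then I2 (30 mol %), 100 °C, same flask
Reagents that add atoms: none
Why: Pyrrolidine condenses with 2 to an α,β-unsaturated iminium ion, and the doubly activated carbon of 1 adds to its β-carbon (Michael addition, forming C3–C4 of ring A); hydrolysis of the resulting enamine releases keto aldehyde 3. The only carbon of 3 that can reach the aldehyde through a six-membered transition state is the methylene of the ethyl ketone, whose enol closes ring A by a 6-(enolendo)-exo-trig aldol addition (C1–C6), and dehydration gives the conjugated 2-methylcyclohexenone 4. Closure through the ester-bearing carbon would give a four-membered ring, so the methyl group must end next to the ring carbonyl. Iodine then iodinates the enolised β-keto ester carbon of 4, HI is lost towards the aryl-bearing carbon, and the cross-conjugated dienone tautomerises to phenol 5, while DMSO reoxidises HI so that iodine turns over. The closest known reaction types are the secondary-amine-catalysed Michael–aldol condensation of β-keto esters with enals to cyclohexenone carboxylates and the iodine/DMSO dehydrogenation of cyclohexenones to phenols. The two stereocentres of 4 are destroyed on aromatisation, so an achiral amine suffices and no stereocontrol is needed. The step needs 1,4- over 1,2-addition to the enal (Knoevenagel condensation), which the iminium ion of a β-aryl enal and the soft stabilised nucleophile favour, and a single dehydrogenation, which the substrate secures because the β-keto ester carbon of 4 is the one readily halogenated position and both ortho positions of the product phenol are blocked.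

Step 2
Reactants: 5 ethyl 2-hydroxy-6-(4-methoxyphenyl)-3-methylbenzoate
Product: 6 ethyl 6-(4-methoxyphenyl)-3-methyl-2-(trifluoromethanesulfonyloxy)benzoate
Conditions: Tf2O, pyridine, CH2Cl2, 0 °C to rt
Reagents that add atoms: trifluoromethanesulfonic anhydride, O=S(=O)(OS(=O)(=O)C(F)(F)F)C(F)(F)F
Why: O-Sulfonylation of a phenol; the salicylate hydroxyl is hydrogen-bonded and flanked on both sides, but the N-triflylpyridinium species formed from Tf2O and pyridine is electrophilic enough to triflate it, and the ester and the anisyl ether are inert.

Step 3
Reactants: 6 ethyl 6-(4-methoxyphenyl)-3-methyl-2-(trifluoromethanesulfonyloxy)benzoate; 7 4-ethynylanisole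
Product: 8 ethyl 6-(4-methoxyphenyl)-2-[(4-methoxyphenyl)ethynyl]-3-methylbenzoate
Conditions: PdCl2(PPh3)2 (5 mol %), CuI (10 mol %), Et3N, DMF, 80 °C
Reagents that add atoms: none
Why: Sonogashira coupling: zerovalent palladium, formed in the flask from the divalent palladium precatalyst, inserts into the C2–OTf bond, which the ortho ester makes electron-poor; the copper acetylide of 7 transmetalates and reductive elimination forms the C2–C(sp) bond. The ester and both methyl ethers are inert to Et3N in DMF at this temperature.

Step 4
Reactants: 8 ethyl 6-(4-methoxyphenyl)-2-[(4-methoxyphenyl)ethynyl]-3-methylbenzoate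
Product: 9 [6-(4-methoxyphenyl)-2-[(4-methoxyphenyl)ethynyl]-3-methylphenyl](phenyl)methanone
Conditions: PhLi (1.1 equiv), THF, −78 °C; H2O quench at −78 °C
Reagents that add atoms: phenyllithium, [Li]c1ccccc1
Why: Nucleophilic acyl substitution of a hindered ester by an aryllithium: the di-ortho-substituted benzoate should give a congested lithium hemiketal alkoxide that is kept at −78 °C and protonated there, so ketone 9 is released only when no phenyllithium is left. Should some of it collapse earlier, the carbonyl of 9 lies between ring B and the alkynyl arm and should take a second phenyl more slowly than 8 takes the first; the diarylalkyne is not carbolithiated at this temperature.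

Step 5
Reactants: 9 [6-(4-methoxyphenyl)-2-[(4-methoxyphenyl)ethynyl]-3-methylphenyl](phenyl)methanone
Product: 10 (4-methoxyphenyl)[6-(4-methoxyphenyl)-2-[(4-methoxyphenyl)ethynyl]-3-methylphenyl](phenyl)methanol (racemic)
Conditions: 4-bromoanisole (3 equiv), n-BuLi (3 equiv), THF, −78 °C; add 9, −78 to 0 °C; H2O
Reagents that add atoms: 4-bromoanisole, COc1ccc(Br)cc1 (used as 4-methoxyphenyllithium, [Li]c1ccc(OC)cc1)
Why: 1,2-Addition of an aryllithium to a non-enolisable diaryl ketone: bromine–lithium exchange gives the aryllithium, addition is the only path open at the carbonyl of 9, and excess reagent with warming to 0 °C should overcome the shielding. The carbinol centre forms as a racemate and is erased in step 6; the lithium alkoxide is quenched cold so that it does not add across the neighbouring alkyne.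

Step 6
Reactants: 10 (4-methoxyphenyl)[6-(4-methoxyphenyl)-2-[(4-methoxyphenyl)ethynyl]-3-methylphenyl](phenyl)methanol
Product: 11 selaginellin A, 4-[[6-(4-hydroxyphenyl)-2-[(4-hydroxyphenyl)ethynyl]-3-methylphenyl](phenyl)methylidene]cyclohexa-2,5-dien-1-one
Conditions: BBr3 (excess), CH2Cl2, −78 to 0 °C; then H2O, 0 °C
Reagents that add atoms: none
Why: Lewis-acid cleavage of three aryl methyl ethers by BBr3 (bromide attacks the O-methyl group of each boron-complexed ether) together with ionisation of the tertiary triaryl carbinol; after hydrolysis the para-hydroxy-substituted trityl cation loses its phenolic proton and becomes the quinone methide (fuchsone formation). The two other phenols are freed in the same operation and no stereocentre remains.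

## Compound list

1 | ethyl 3-oxopentanoate | CCC(=O)CC(=O)OCC | starting material
2 | (E)-4-methoxycinnamaldehyde | COc1ccc(/C=C/C=O)cc1 | starting material
3 | ethyl 2-[1-(4-methoxyphenyl)-3-oxopropyl]-3-oxopentanoate (racemic mixture of diastereomers, not isolated) | CCC(=O)C(C(=O)OCC)C(CC=O)c1ccc(OC)cc1 | intermediate
4 | ethyl 6-(4-methoxyphenyl)-3-methyl-2-oxocyclohex-3-ene-1-carboxylate (racemic mixture of diastereomers, not isolated) | CCOC(=O)C1C(=O)C(C)=CCC1c1ccc(OC)cc1 | intermediate
5 | ethyl 2-hydroxy-6-(4-methoxyphenyl)-3-methylbenzoate | CCOC(=O)c1c(-c2ccc(OC)cc2)ccc(C)c1O | intermediate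
6 | ethyl 6-(4-methoxyphenyl)-3-methyl-2-(trifluoromethanesulfonyloxy)benzoate | CCOC(=O)c1c(-c2ccc(OC)cc2)ccc(C)c1OS(=O)(=O)C(F)(F)F | intermediate
7 | 4-ethynylanisole | C#Cc1ccc(OC)cc1 | starting material
8 | ethyl 6-(4-methoxyphenyl)-2-[(4-methoxyphenyl)ethynyl]-3-methylbenzoate | CCOC(=O)c1c(-c2ccc(OC)cc2)ccc(C)c1C#Cc1ccc(OC)cc1 | intermediate
9 | [6-(4-methoxyphenyl)-2-[(4-methoxyphenyl)ethynyl]-3-methylphenyl](phenyl)methanone | O=C(c1ccccc1)c1c(-c2ccc(OC)cc2)ccc(C)c1C#Cc1ccc(OC)cc1 | intermediate
10 | (4-methoxyphenyl)[6-(4-methoxyphenyl)-2-[(4-methoxyphenyl)ethynyl]-3-methylphenyl](phenyl)methanol (racemic) | OC(c1ccccc1)(c1ccc(OC)cc1)c1c(-c2ccc(OC)cc2)ccc(C)c1C#Cc1ccc(OC)cc1 | intermediate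
11 | selaginellin A | Cc1ccc(-c2ccc(O)cc2)c(C(=C2C=CC(=O)C=C2)c2ccccc2)c1C#Cc1ccc(O)cc1 | target

## Step count and least certain steps

Total step count: 6. Longest linear sequence: 6 steps (from 1 and 2 to 11; 7 enters at step 3).

**Step 1 (key step).**
- Risk: the enal may be diverted into 1,2-addition (Knoevenagel condensation and electrocyclisation to a 2H-pyran), or the Michael adduct may close through its enol oxygen to a lactol that dehydrates to a 4H-pyran. The enol oxygen reaches the aldehyde more easily than the weakly acidic ethyl-ketone methylene does. In the oxidation stage, ring iodination of the anisyl group or of C5 could compete with dehydrogenation.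
- Fallback: it sets out from 1, avoids both amine catalysis and the oxidation, and returns at 5. Compound 1 is silylated (TMSCl, Et3N) to ethyl 3-(trimethylsilyloxy)pent-2-enoate F1 (geometry immaterial). F1 is deprotonated at the γ-carbon with LDA and silylated again to 1-ethoxy-1,3-bis(trimethylsilyloxy)penta-1,3-diene F2. Separately, commercial 4'-methoxyacetophenone is formylated (HCO2Et, NaOEt) to 3-hydroxy-1-(4-methoxyphenyl)prop-2-en-1-one F3, which is acetalised (HC(OMe)3, MeOH, acid) to 3,3-dimethoxy-1-(4-methoxyphenyl)propan-1-one F4. With TiCl4 in CH2Cl2 from −78 °C to rt, the terminal carbon of F2 should attack the acetal carbon of F4 and the central carbon should close onto the ketone (formal [3+3] cyclocondensation of a 1,3-bis(silyl enol ether) with a β-keto acetal). Loss of methanol and water gives 5 directly at the aromatic oxidation level.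

**Step 4.**
- Risk: the tetrahedral adduct may collapse before the quench, after which a second phenyl adds to the freed ketone. At the other extreme the shielded ester may not react at −78 °C, and warming would invite carbolithiation of the alkyne.
- Fallback: it sets out from 8 and returns at 9, taking the ester through the aldehyde oxidation level so that each carbon nucleophile can add only once. DIBAL-H (CH2Cl2, −78 to 0 °C) reduces 8 to [6-(4-methoxyphenyl)-2-[(4-methoxyphenyl)ethynyl]-3-methylphenyl]methanol F5. Dess–Martin periodinane oxidises it to 6-(4-methoxyphenyl)-2-[(4-methoxyphenyl)ethynyl]-3-methylbenzaldehyde F6. PhMgBr (THF, 0 °C) gives racemic [6-(4-methoxyphenyl)-2-[(4-methoxyphenyl)ethynyl]-3-methylphenyl](phenyl)methanol F7, and a second Dess–Martin oxidation gives 9.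

**Step 6.**
- Risk: the triaryl cation that BBr3 generates at the outset persists through the slow cleavage of three ethers. It may close onto ring B by Friedel–Crafts attack to form a 9,9-diarylfluorene, and the HBr released may add across the electron-rich alkyne.
- Fallback: it sets out from 5 and returns at 11, moving the only strong Lewis-acid treatment to a stage with neither alkyne nor carbinol and carrying the phenols as silyl ethers. BBr3 (CH2Cl2, −78 to 0 °C) cleaves the one methyl ether of 5 to ethyl 2-hydroxy-6-(4-hydroxyphenyl)-3-methylbenzoate F8. TBSCl and imidazole silylate the free ring B phenol and not the hydrogen-bonded, flanked salicylate hydroxyl, giving ethyl 6-[4-(tert-butyldimethylsilyloxy)phenyl]-2-hydroxy-3-methylbenzoate F9. Tf2O and pyridine then give ethyl 6-[4-(tert-butyldimethylsilyloxy)phenyl]-3-methyl-2-(trifluoromethanesulfonyloxy)benzoate F10. Sonogashira coupling of F10 with commercial tert-butyl(4-ethynylphenoxy)dimethylsilane gives ethyl 6-[4-(tert-butyldimethylsilyloxy)phenyl]-2-[[4-(tert-butyldimethylsilyloxy)phenyl]ethynyl]-3-methylbenzoate F11. PhLi at −78 °C gives [6-[4-(tert-butyldimethylsilyloxy)phenyl]-2-[[4-(tert-butyldimethylsilyloxy)phenyl]ethynyl]-3-methylphenyl](phenyl)methanone F12. The aryllithium made from (4-bromophenoxy)(tert-butyl)dimethylsilane and n-BuLi adds to F12 to give the racemic tris-silyl carbinol [4-(tert-butyldimethylsilyloxy)phenyl][6-[4-(tert-butyldimethylsilyloxy)phenyl]-2-[[4-(tert-butyldimethylsilyloxy)phenyl]ethynyl]-3-methylphenyl](phenyl)methanol F13. TBAF buffered with AcOH (THF, 0 °C) removes the three silyl groups to give (4-hydroxyphenyl)[6-(4-hydroxyphenyl)-2-[(4-hydroxyphenyl)ethynyl]-3-methylphenyl](phenyl)methanol F14, which is not isolated, and dilute aqueous acid on work-up dehydrates it to 11.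

**Step 3.**
- Risk: oxidative addition and transmetalation at a C–OTf bond flanked by methyl and ester may be slow. Copper-mediated oxidative homocoupling of 7 would then consume the alkyne, and S–O cleavage of the triflate would return 5.
- Fallback: it sets out from 7 and returns at 8, replacing the copper acetylide by a preformed zinc acetylide (Negishi alkynylation), which cannot homocouple oxidatively and transmetalates faster. Compound 7 is deprotonated with n-BuLi (THF, −78 °C) and treated with ZnCl2 to give [(4-methoxyphenyl)ethynyl]zinc chloride F15. F15 is coupled with triflate 6 using Pd(PPh3)4 (zerovalent palladium) in THF at 60 °C to give 8.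

## Further compounds

F1 | step 1 | ethyl 3-(trimethylsilyloxy)pent-2-enoate (E/Z mixture) | CCC(O[Si](C)(C)C)=CC(=O)OCC
F2 | step 1 | 1-ethoxy-1,3-bis(trimethylsilyloxy)penta-1,3-diene (mixture of geometric isomers) | CC=C(O[Si](C)(C)C)C=C(OCC)O[Si](C)(C)C
F3 | step 1 | 3-hydroxy-1-(4-methoxyphenyl)prop-2-en-1-one | COc1ccc(C(=O)C=CO)cc1
F4 | step 1 | 3,3-dimethoxy-1-(4-methoxyphenyl)propan-1-one | COc1ccc(C(=O)CC(OC)OC)cc1
F5 | step 4 | [6-(4-methoxyphenyl)-2-[(4-methoxyphenyl)ethynyl]-3-methylphenyl]methanol | OCc1c(-c2ccc(OC)cc2)ccc(C)c1C#Cc1ccc(OC)cc1
F6 | step 4 | 6-(4-methoxyphenyl)-2-[(4-methoxyphenyl)ethynyl]-3-methylbenzaldehyde | O=Cc1c(-c2ccc(OC)cc2)ccc(C)c1C#Cc1ccc(OC)cc1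
F7 | step 4 | [6-(4-methoxyphenyl)-2-[(4-methoxyphenyl)ethynyl]-3-methylphenyl](phenyl)methanol (racemic) | OC(c1ccccc1)c1c(-c2ccc(OC)cc2)ccc(C)c1C#Cc1ccc(OC)cc1
F8 | step 6 | ethyl 2-hydroxy-6-(4-hydroxyphenyl)-3-methylbenzoate | CCOC(=O)c1c(-c2ccc(O)cc2)ccc(C)c1O
F9 | step 6 | ethyl 6-[4-(tert-butyldimethylsilyloxy)phenyl]-2-hydroxy-3-methylbenzoate | CCOC(=O)c1c(-c2ccc(O[Si](C)(C)C(C)(C)C)cc2)ccc(C)c1O
F10 | step 6 | ethyl 6-[4-(tert-butyldimethylsilyloxy)phenyl]-3-methyl-2-(trifluoromethanesulfonyloxy)benzoate | CCOC(=O)c1c(-c2ccc(O[Si](C)(C)C(C)(C)C)cc2)ccc(C)c1OS(=O)(=O)C(F)(F)F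
F11 | step 6 | ethyl 6-[4-(tert-butyldimethylsilyloxy)phenyl]-2-[[4-(tert-butyldimethylsilyloxy)phenyl]ethynyl]-3-methylbenzoate | CCOC(=O)c1c(-c2ccc(O[Si](C)(C)C(C)(C)C)cc2)ccc(C)c1C#Cc1ccc(O[Si](C)(C)C(C)(C)C)cc1
F12 | step 6 | [6-[4-(tert-butyldimethylsilyloxy)phenyl]-2-[[4-(tert-butyldimethylsilyloxy)phenyl]ethynyl]-3-methylphenyl](phenyl)methanone | O=C(c1ccccc1)c1c(-c2ccc(O[Si](C)(C)C(C)(C)C)cc2)ccc(C)c1C#Cc1ccc(O[Si](C)(C)C(C)(C)C)cc1
F13 | step 6 | [4-(tert-butyldimethylsilyloxy)phenyl][6-[4-(tert-butyldimethylsilyloxy)phenyl]-2-[[4-(tert-butyldimethylsilyloxy)phenyl]ethynyl]-3-methylphenyl](phenyl)methanol (racemic) | OC(c1ccccc1)(c1ccc(O[Si](C)(C)C(C)(C)C)cc1)c1c(-c2ccc(O[Si](C)(C)C(C)(C)C)cc2)ccc(C)c1C#Cc1ccc(O[Si](C)(C)C(C)(C)C)cc1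
F14 | step 6 | (4-hydroxyphenyl)[6-(4-hydroxyphenyl)-2-[(4-hydroxyphenyl)ethynyl]-3-methylphenyl](phenyl)methanol (racemic, not isolated) | OC(c1ccccc1)(c1ccc(O)cc1)c1c(-c2ccc(O)cc2)ccc(C)c1C#Cc1ccc(O)cc1
F15 | step 3 | [(4-methoxyphenyl)ethynyl]zinc chloride | COc1ccc(C#C[Zn]Cl)cc1
A1 | alternative 1 | [6-chloro-2-[(4-methoxyphenyl)ethynyl]-3-methylphenyl](phenyl)methanone | Cc1ccc(Cl)c(C(=O)c2ccccc2)c1C#Cc1ccc(OC)cc1
A2 | alternative 1 | 4-chloro-2-iodotoluene | Cc1ccc(Cl)cc1I
A3 | alternative 1 | benzoic anhydride | O=C(OC(=O)c1ccccc1)c1ccccc1
A4 | alternative 1 | norbornene | C1=CC2CCC1C2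
A5 | alternative 2 | 3,4-bis(4-methoxyphenyl)-7-methyl-3-phenylisobenzofuran-1(3H)-one (racemic) | Cc1ccc(-c2ccc(OC)cc2)c2c1C(=O)OC2(c1ccccc1)c1ccc(OC)cc1
A6 | alternative 2 | 1,3-bis(4-methoxyphenyl)-1-phenylprop-2-yn-1-yl but-2-ynoate (racemic) | CC#CC(=O)OC(c1ccccc1)(c1ccc(OC)cc1)C#Cc1ccc(OC)cc1
A7 | alternative 2 | acetylene | C#C
A8 | alternative 3 | 3,8-bis(4-methoxyphenyl)-5-methyl-1H-isochromen-1-one | Cc1ccc(-c2ccc(OC)cc2)c2c1C=C(c1ccc(OC)cc1)OC2=O
A9 | alternative 3 | 6-(4-methoxyphenyl)-2,3-dimethylbenzoic acid | Cc1ccc(-c2ccc(OC)cc2)c(C(=O)O)c1C
A10 | alternative 3 | methyl 4-methoxybenzoate | COC(=O)c1ccc(OC)cc1
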